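(Readings and results are calculated with made-up constants; noise was put on by code.)

The coupling partner was the setting the earlier runs had turned, so I started there.

| setting | amber | blue | flask |
|---|---|---|---|
| left-handed substrate | 10 mM | 10 mM | 10 mM |
| right-handed substrate | 10 mM | 10 mM | 10 mM |
| coupling partner | 27 mM | 60 mM | 40.0 mM |
| free catalyst | 0.27 mM | 0.27 mM | 0.27 mM |
| precatalyst | 2 mM | 2 mM | 2.0 mM |
| remark | run made earlier | run made earlier |  |
| time |  |  | 2.5 d |

| run | time / d | left-handed substrate / % | right-handed substrate / % |
|---|---|---|---|
| amber | 0.625 | 33.2 | 33.7 |
| amber | 1.25 | 29.7 | 30.0 |
| amber | 1.67 | 28.4 | 29.1 |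
| amber | 2.50 | 27.1 | 26.7 |
| amber | 3.00 | 25.9 | 26.3 |
| blue | 0.625 | 26.5 | 27.6 |
| blue | 1.25 | 22.5 | 22.8 |
| blue | 1.67 | 22.4 | 21.8 |
| blue | 2.50 | 20.2 | 19.7 |
| blue | 3.00 | 19.8 | 20.0 |

(scatter of a reading: 0.5 percentage points)

- free catalyst is single-handed; left-handed substrate and right-handed substrate are mirror images of each other, charged as a racemate, each of them at the stated concentration
- the analysis behind the earlier runs scatters by 0.5 percentage points, standard deviation
- an excess is below zero if the other one leads

1. part of the left-handed substrate and right-handed substrate charged together that has reacted at 2.5 d
2. excess of left-handed product over right-handed product in the product at 2.5 d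
3. excess of right-handed substrate over left-handed substrate among what is left of the two at 2.5 d

1. Coupling partner. By hand, more of it should mean more conversion. At 2.50 d the amber run had reacted 46.2% and the blue run 60.1%. So 33.0 mM of extra partner turned just 2.78 mM more substrate.

2. Returns like that call for counting in doublings. I read a doubling gain of 12 percentage points, the points of conversion won at a fixed time per doubling of the partner charge, substrates and catalysts held. Counting up from the amber run, I reckoned 53.0% for the flask with 40.0 mM.

3. Free catalyst and precatalyst. By hand, more free catalyst should speed coupling, but both runs held the same charges of each, so the readings gave me no figure. The flask holds those charges too.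

4. Handedness. I took the racemate as the zero of the excess scale. At 2.50 d, right-handed minus left-handed substrate read −0.4 points in amber and −0.5 points in blue, against a scatter of 0.5 points per reading. In a plain kinetic resolution, product excess is that gap over conversion, so I committed to zero for both excesses.

5. The forecast gave 53%, 0.2% and 0.2%: "This fits weak kinetic selectivity, erased by reversibility".

6. The flask gave 52.8%, 9.66% and 0.0243%.

    left-handed product ⇌ right-handed product (k = 3.10 × 10⁻⁶ /s)
    coupling partner + free catalyst + right-handed substrate → free catalyst + right-handed product (k = 2.00 /M²/s)
    precatalyst → racemization catalyst (k = 6.70 × 10⁻⁵ /s)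
    coupling partner + free catalyst + left-handed substrate → free catalyst + left-handed product (k = 3.60 /M²/s)
    left-handed substrate + racemization catalyst ⇌ right-handed substrate + racemization catalyst, rate k5*[racemization catalyst]*[left-handed substrate] forward; the back reaction follows from the equilibrium constant (k = 0.160 /M/s)
    2 coupling partner → self-condensation product (k = 0.00110 /M/s)

7. My conversion stood, but my zero for the product did not. In the flask, coupling used left-handed substrate at 0.18 of the forward racemization rate at 0.0828 d, and at 0.0022 of it at 2.50 d. At 2.5 d in the flask, each substrate stood at 23.6% while left-handed product held 29.0% against 23.9% right-handed. For the neighbour flask with 68 mM of partner, 12 points per doubling gives 62.3%; that flask reached 61.2%.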